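**Retrosynthetic overview**

- The target quinone is numbered C1(=O), C2(Me), C3(heneicosyl), C4(=O), C5(OMe), C6(H). The oxygens on C1 and C5 are meta with the chain on C3, so the ring is an oxidised 5-alkylresorcinol of a tetraketide started by a C22 acyl unit, and the C4 oxygen sits on the carbon that carried the polyketide carboxyl.
- Late stage: C4=O comes from C4–H by oxidation para to the C1 phenol, and C4–H from C4–CO2 by decarboxylation. C5–OMe is set while the C1 oxygen is masked as a benzyl ether.
- Ring formation (the only ring made): the benzene ring is closed by C3–C4 aldol condensation of the α-carbon of a 1,3-dioxin-4-one onto the chain ketone of a diketo-dioxinone. The dioxinone ring comes with the starting material and is opened later.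
- Chain assembly: C2–C3 by Claisen acylation of a keto-dioxinone dianion with the C22 Weinreb amide; C6–C1 by acylation of the dioxinone dienolate with propanoyl chloride.

Key step: step 4

Remark: the target has no stereocentre. The side chain of 10 is numbered C1' (CH2 on the dioxinone), C2' (C=O), C3' (CHMe) and C4' (C=O bearing the heneicosyl); C3' forms racemic, is enolisable and becomes an sp2 ring carbon in step 4.

**Step 1**
Reactants: 1 2,2,6-trimethyl-4H-1,3-dioxin-4-one; 2 propanoyl chloride
Product: 4 2,2-dimethyl-6-(2-oxobutyl)-4H-1,3-dioxin-4-one, via lithium dienolate 3 (not isolated)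
Conditions: LiN(SiMe3)2 (2 equiv), 1 (2 equiv), THF, −78 °C; then 2 (1 equiv), −78 °C; aq. NH4Cl
Reagents that add atoms: none
Why: Vinylogous Claisen acylation, in which the γ-deprotonated dioxinone 3 is acylated at its terminal carbon by the acid chloride, the second equivalent of 3 taking up the acidic proton of 4 so that the chloride is used up cleanly.

**Step 2**
Reactants: 5 docosanoic acid
Product: 7 N-methoxy-N-methyldocosanamide, via 1-docosanoylimidazole 6 (not isolated)
Conditions: 1,1'-carbonyldiimidazole, THF, 45 °C; then MeNH(OMe)·HCl, rt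
Reagents that add atoms: N,O-dimethylhydroxylamine hydrochloride, CNOC.Cl
Why: Standard Weinreb amide synthesis by acyl imidazole activation and aminolysis, giving an acyl donor that cannot over-react in step 3.

**Step 3**
Reactants: 4 2,2-dimethyl-6-(2-oxobutyl)-4H-1,3-dioxin-4-one; 7 N-methoxy-N-methyldocosanamide
Product: 10 2,2-dimethyl-6-(3-methyl-2,4-dioxopentacosyl)-4H-1,3-dioxin-4-one, via dilithium dianion 8 (not isolated), via tetrahedral lithium adduct 9 (not isolated)
Conditions: LiN(iPr)2 (2.2 equiv), THF, −78 to −40 °C; then 7 in THF, −78 to −20 °C; 1 M HCl, 0 °C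
Reagents that add atoms: none
Why: Claisen condensation of a 1,3-dicarbonyl-type dianion, in which the second, kinetic deprotonation puts the more reactive carbanion on the ethyl CH2 (C3'), which alone attacks the amide, and the chelated adduct 9 releases the acidic 2-methyl-1,3-diketone only on the acid quench, so it can neither quench 8 nor be acylated again (C3' forms racemic).

**Step 4**
Reactants: 10 2,2-dimethyl-6-(3-methyl-2,4-dioxopentacosyl)-4H-1,3-dioxin-4-one
Product: 13 5-heneicosyl-7-hydroxy-2,2,6-trimethyl-4H-1,3-benzodioxin-4-one, via aldol adduct 11 (not isolated), via cyclohexadienone tautomer 12 (not isolated)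
Conditions: Et3N, CH2Cl2, rt
Reagents that add atoms: none
Why: Et3N removes a proton from the doubly activated C1' methylene, and the cross-conjugated dienolate attacks through the dioxinone α-carbon (future C4) the C4' ketone bearing the heneicosyl chain (future C3) to give aldol adduct 11. E1cB loss of water across C3'–C4' then gives dienone 12, whose remaining ring C–H shifts to oxygen, so that aromatisation pulls the reversible aldol forward. The closest known reaction is the amine-mediated aldol aromatisation of diketo-dioxinones to isopropylidene-protected resorcylates, the laboratory form of orsellinate-type polyketide folding. The six-membered carbocycle closes 6-exo-trig on the ketone with the dioxinone enolate C=C outside the new ring (enolexo), a favoured mode, and the stereocentres of 11 are all lost on aromatisation. The step needs C–C closure at the dioxinone α-carbon in preference to O-cyclisation to a pyranone or acyl transfer to the carboxyl carbon, and this is secured because the acetonide holds the carboxyl and the future C5 oxygen as a vinylogous ester that is no acyl donor at room temperature, while C4' is the only ketone six atoms from a nucleophilic carbon. Because the nucleophile is fixed at the ester terminus, the methyl between the two ketones can only end on C2, between the free hydroxyl on C1 and the chain on C3.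

**Step 5**
Reactants: 13 5-heneicosyl-7-hydroxy-2,2,6-trimethyl-4H-1,3-benzodioxin-4-one
Product: 14 7-(benzyloxy)-5-heneicosyl-2,2,6-trimethyl-4H-1,3-benzodioxin-4-one
Conditions: BnBr, K2CO3, DMF, 50 °C
Reagents that add atoms: benzyl bromide, BrCc1ccccc1
Why: Williamson etherification of the only free phenol (the C1 oxygen, acidic because it is para to the ring carbonyl), the C5 oxygen being held in the acetonide.

**Step 6**
Reactants: 14 7-(benzyloxy)-5-heneicosyl-2,2,6-trimethyl-4H-1,3-benzodioxin-4-one
Product: 16 3-(benzyloxy)-5-heneicosyl-4-methylphenol, via salicylic acid 15 (not isolated)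
Conditions: KOH, DMSO/H2O, 90 °C; then AcOH, 120 °C
Reagents that add atoms: none
Why: Saponification of the aryl acylal ester releases acetone and the salicylate, and after acidification the ortho-hydroxy, para-alkoxy, di-ortho-substituted benzoic acid 15 should undergo thermal protodecarboxylation by ipso protonation, as orsellinic-type acids do, while the benzyl ether is inert to both stages.

**Step 7**
Reactants: 16 3-(benzyloxy)-5-heneicosyl-4-methylphenol
Product: 17 1-(benzyloxy)-3-heneicosyl-5-methoxy-2-methylbenzene
Conditions: MeI, K2CO3, DMF, 40 °C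
Reagents that add atoms: iodomethane, CI
Why: Williamson methylation of the single free phenol, which is the C5 oxygen released from the acetonide.

**Step 8**
Reactants: 17 1-(benzyloxy)-3-heneicosyl-5-methoxy-2-methylbenzene
Product: 18 3-heneicosyl-5-methoxy-2-methylphenol
Conditions: H2 (1 atm), 10% Pd/C, EtOAc/THF, rt
Reagents that add atoms: none
Why: Catalytic hydrogenolysis of the benzyl aryl ether, to which the methyl ether and the saturated chain are inert.

**Step 9**
Reactants: 18 3-heneicosyl-5-methoxy-2-methylphenol
Product: 19 2-heneicosyl-6-methoxy-3-methyl-1,4-benzoquinone (CNP0104330.0)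
Conditions: (KSO3)2NO (2.5 equiv), KH2PO4, methyltrioctylammonium chloride (cat.), CH2Cl2/H2O, rt
Reagents that add atoms: dipotassium nitrosodisulfonate, [K+].[K+].[O]N(S(=O)(=O)[O-])S(=O)(=O)[O-]
Why: Teuber oxidation, in which one nitroxide radical abstracts the phenolic hydrogen and a second couples at the unsubstituted para carbon C4 and then loses imidodisulfonate to give the para-quinone, as in the oxidation of 3-methoxy-5-alkylphenols to 2-methoxy-6-alkyl-1,4-benzoquinones; phase transfer brings the lipophilic phenol and the salt together.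

**Compound list**

1 | 2,2,6-trimethyl-4H-1,3-dioxin-4-one | CC1=CC(=O)OC(C)(C)O1 | starting material
2 | propanoyl chloride | CCC(=O)Cl | starting material
3 | lithium 2,2-dimethyl-6-methylidene-6H-1,3-dioxin-4-olate (dienolate of 1) | [Li+].[O-]C1=CC(=C)OC(C)(C)O1 | intermediate
4 | 2,2-dimethyl-6-(2-oxobutyl)-4H-1,3-dioxin-4-one | CCC(=O)CC1=CC(=O)OC(C)(C)O1 | intermediate
5 | docosanoic acid | CCCCCCCCCCCCCCCCCCCCCC(=O)O | starting material
6 | 1-docosanoylimidazole | CCCCCCCCCCCCCCCCCCCCCC(=O)n1ccnc1 | intermediate
7 | N-methoxy-N-methyldocosanamide | CCCCCCCCCCCCCCCCCCCCCC(=O)N(C)OC | intermediate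
8 | dilithium bis-enolate (dianion) of 4 | [Li+].[Li+].CC=C([O-])C=C1C=C([O-])OC(C)(C)O1 | intermediate
9 | dilithium tetrahedral adduct of 8 and 7 (N-methoxy-N-methyl hemiaminal alkoxide, enolate retained) | [Li+].[Li+].CCCCCCCCCCCCCCCCCCCCCC([O-])(N(C)OC)C(C)C(=O)C=C1C=C([O-])OC(C)(C)O1 | intermediate
10 | 2,2-dimethyl-6-(3-methyl-2,4-dioxopentacosyl)-4H-1,3-dioxin-4-one (racemic at C3', tautomer mixture) | CCCCCCCCCCCCCCCCCCCCCC(=O)C(C)C(=O)CC1=CC(=O)OC(C)(C)O1 | intermediate
11 | 5-heneicosyl-5-hydroxy-2,2,6-trimethyl-4a,5-dihydro-4H-1,3-benzodioxine-4,7(6H)-dione (aldol adduct, diastereomer mixture) | CCCCCCCCCCCCCCCCCCCCCC1(O)C(C)C(=O)C=C2OC(C)(C)OC(=O)C12 | intermediate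
12 | 5-heneicosyl-2,2,6-trimethyl-4H-1,3-benzodioxine-4,7(4aH)-dione (keto tautomer of 13) | CCCCCCCCCCCCCCCCCCCCCC1=C(C)C(=O)C=C2OC(C)(C)OC(=O)C12 | intermediate
13 | 5-heneicosyl-7-hydroxy-2,2,6-trimethyl-4H-1,3-benzodioxin-4-one | CCCCCCCCCCCCCCCCCCCCCc1c(C)c(O)cc2OC(C)(C)OC(=O)c12 | intermediate
14 | 7-(benzyloxy)-5-heneicosyl-2,2,6-trimethyl-4H-1,3-benzodioxin-4-one | CCCCCCCCCCCCCCCCCCCCCc1c(C)c(OCc3ccccc3)cc2OC(C)(C)OC(=O)c12 | intermediate
15 | 4-(benzyloxy)-2-heneicosyl-6-hydroxy-3-methylbenzoic acid (potassium salt until acidified) | CCCCCCCCCCCCCCCCCCCCCc1c(C)c(OCc2ccccc2)cc(O)c1C(=O)O | intermediate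
16 | 3-(benzyloxy)-5-heneicosyl-4-methylphenol | CCCCCCCCCCCCCCCCCCCCCc1cc(O)cc(OCc2ccccc2)c1C | intermediate
17 | 1-(benzyloxy)-3-heneicosyl-5-methoxy-2-methylbenzene | CCCCCCCCCCCCCCCCCCCCCc1cc(OC)cc(OCc2ccccc2)c1C | intermediate
18 | 3-heneicosyl-5-methoxy-2-methylphenol | CCCCCCCCCCCCCCCCCCCCCc1cc(OC)cc(O)c1C | intermediate
19 | 2-heneicosyl-6-methoxy-3-methyl-1,4-benzoquinone | CCCCCCCCCCCCCCCCCCCCCC1=C(C)C(=O)C=C(OC)C1=O | target

**Totals**

Total step count: 9. Longest linear sequence: 8 steps (1 → 4 → 10 → 13 → 14 → 16 → 17 → 18 → 19; step 2 is a one-step side branch).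

**Steps most likely to fail**

Step 4. Under the weak amine base the aldol may stay reversible and stall before dehydration, or the 2-methyl-1,3-diketone may fragment by retro-Claisen cleavage or close through oxygen if traces of acid are present. The fallback sets out from 10 and keeps the same ring-forming bond but uses an open-chain β-keto ester nucleophile. Heating 10 in toluene at 110 °C with methanol opens the dioxinone by retro-[4+2] loss of acetone, and the acylketene is trapped as methyl 6-methyl-3,5,7-trioxooctacosanoate F3. Cs2CO3 in MeOH, followed by HCl in MeOH for the dehydration, should cyclise F3 by attack of its ester α-carbon on the chain ketone to methyl 2-heneicosyl-4,6-dihydroxy-3-methylbenzoate F4. BnBr and K2CO3 in acetone etherify only the hydroxyl that is not hydrogen-bonded to the ester, giving methyl 4-(benzyloxy)-2-heneicosyl-6-hydroxy-3-methylbenzoate F5. KOH in DMSO/H2O saponifies F5 to acid 15, where the route is rejoined inside step 6.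

Step 3. The strongly basic secondary carbanion of 8 may take a proton from the α-CH2 of the amide instead of adding to it, the C22 amide may fall out of solution at low temperature, and the regenerated monoanion may be acylated at its central carbon. The fallback sets out from 4 and 7 and makes the bond at the aldehyde oxidation level. Compound 7 is reduced with (iBu)2AlH in THF at −78 °C to docosanal F1. Dianion 8, made from 4 as before, adds to F1 at −78 °C to give 6-(4-hydroxy-3-methyl-2-oxopentacosyl)-2,2-dimethyl-4H-1,3-dioxin-4-one F2 as a diastereomer mixture. Dess–Martin periodinane in CH2Cl2 at rt oxidises F2 to 10, where the route is rejoined.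

Step 6. Loss of CO2 from an acid that carries only one free hydroxyl may be incomplete, and forcing the acid stage may begin to cleave the benzyl ether. The fallback sets out from 13, replaces steps 5 to 9 and moves the differentiation of the two oxygens to the quinone stage. KOH in DMSO/H2O hydrolyses unprotected 13 to 2-heneicosyl-4,6-dihydroxy-3-methylbenzoic acid F6. With hydroxyls both ortho and para to the carboxyl, F6 should lose CO2 on acidification and gentle heating to give 5-heneicosyl-4-methylbenzene-1,3-diol F7. (KSO3)2NO oxidises F7 at the only free position para to a hydroxyl (the other para position carries the methyl) to 2-heneicosyl-6-hydroxy-3-methyl-1,4-benzoquinone F8. The single vinylogous-acid hydroxyl of F8 is then etherified with MeOH and catalytic H2SO4 to give 19.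

**Further compounds**

F1 | step 3 | docosanal | CCCCCCCCCCCCCCCCCCCCCC=O
F2 | step 3 | 6-(4-hydroxy-3-methyl-2-oxopentacosyl)-2,2-dimethyl-4H-1,3-dioxin-4-one | CCCCCCCCCCCCCCCCCCCCCC(O)C(C)C(=O)CC1=CC(=O)OC(C)(C)O1
F3 | step 4 | methyl 6-methyl-3,5,7-trioxooctacosanoate | CCCCCCCCCCCCCCCCCCCCCC(=O)C(C)C(=O)CC(=O)CC(=O)OC
F4 | step 4 | methyl 2-heneicosyl-4,6-dihydroxy-3-methylbenzoate | CCCCCCCCCCCCCCCCCCCCCc1c(C)c(O)cc(O)c1C(=O)OC
F5 | step 4 | methyl 4-(benzyloxy)-2-heneicosyl-6-hydroxy-3-methylbenzoate | CCCCCCCCCCCCCCCCCCCCCc1c(C)c(OCc2ccccc2)cc(O)c1C(=O)OC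
F6 | step 6 | 2-heneicosyl-4,6-dihydroxy-3-methylbenzoic acid | CCCCCCCCCCCCCCCCCCCCCc1c(C)c(O)cc(O)c1C(=O)O
F7 | step 6 | 5-heneicosyl-4-methylbenzene-1,3-diol | CCCCCCCCCCCCCCCCCCCCCc1cc(O)cc(O)c1C
F8 | step 6 | 2-heneicosyl-6-hydroxy-3-methyl-1,4-benzoquinone | CCCCCCCCCCCCCCCCCCCCCC1=C(C)C(=O)C=C(O)C1=O
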